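**Plan**

- Retrosynthesis: the depside C(=O)–O bond between the ring A carbonyl and the ring B phenol oxygen is cut first. Then, in each ring, the C1–carbonyl bond and the neighbouring C6–alkyl bond are cut together, leading back to a 3-alkoxybenzyne whose triple bond is the ring bond C1–C6.
- Enabling feature: in ring A and ring B alike, the carboxyl-bearing carbon C1 lies between the alkyl-bearing C6 and the methoxy-bearing C2. The C2 methoxy oxygen polarises the C1–C6 aryne so that the alkyl Grignard enters at C6 and the carbon electrophile at C1.
- Forward: ring B is dressed first from 3-fluoro-5-methoxyphenol, whose two oxygens are already differentiated (lithiation, aryne, propyl addition, formylation). Ring A comes the same way in one step from 1-fluoro-3,5-dimethoxybenzene with the pentyl Grignard and CO2.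
- The two rings are then joined by esterification, and the ring B aldehyde is oxidised to the acid last.
- Stereochemistry: the target has no stereocenter and no stereogenic double bond, so nothing has to be set.

Key step: step 2

Assumption: the two Grignard solutions are bought and counted as starting materials, because their alkyl chains end up in the target.

**Step 1**
Reactants: 1 3-fluoro-5-methoxyphenol
Product: 2 (3-fluoro-5-methoxyphenoxy)triisopropylsilane
Conditions: i-Pr3SiCl, imidazole, DMF, rt
Reagents that add atoms: chlorotriisopropylsilane, CC(C)[Si](Cl)(C(C)C)C(C)C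
Why: Imidazole-promoted silyl ether formation at the only OH should be clean, and the bulky, weakly coordinating silyl ether tolerates organolithium and Grignard reagents and shields its own two ortho C–H bonds in step 2.

**Step 2**
Reactants: 2 (3-fluoro-5-methoxyphenoxy)triisopropylsilane; 3 propylmagnesium chloride
Product: 8 2-methoxy-6-propyl-4-(triisopropylsilyloxy)benzaldehyde, via aryllithium 4 (not isolated), via aryne 5 (not isolated), via arylmagnesium chloride 6 (not isolated), via magnesium hemiaminal alkoxide 7 (not isolated)
Conditions: n-BuLi, THF, −78 °C; then PrMgCl (excess), −78 °C to rt; then DMF (excess), 0 °C to rt; 1 M aq. HCl work-up, 0 °C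
Reagents that add atoms: N,N-dimethylformamide, CN(C)C=O
Why: Directed ortho-lithiation of 2 at the C–H between F and OMe gives 4, which loses LiF on warming to give aryne 5; the Grignard reagent adds across the triple bond (carbomagnesiation) to give 6, and Bouveault formylation with DMF followed by hydrolysis of 7 gives 8. The closest known reaction type is the three-component coupling of a 3-alkoxybenzyne, generated from a 3-alkoxyfluoroarene with n-BuLi, with a Grignard reagent and a carbon electrophile. No ring is closed and no stereocenter is formed. The first selectivity needed is the lithiation site: the C–H flanked by F (the strongest acidifying group) and OMe (which coordinates lithium) should be removed, whereas the two C–H bonds beside the bulky, poorly coordinating silyloxy group are shielded. The second is the direction of addition: the methoxy group beside the triple bond withdraws sigma electrons, which distorts the aryne and stabilises negative charge on the adjacent carbon, so propyl enters at the distal carbon (the former C–F) and magnesium ends up ortho to OMe, where it is also chelated; the silyloxy group is meta to the attacked carbon and too remote to compete. Having the Grignard reagent in excess before warming should let it outcompete 4 and any butyl species for the aryne.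

**Step 3**
Reactants: 8 2-methoxy-6-propyl-4-(triisopropylsilyloxy)benzaldehyde
Product: 9 4-hydroxy-2-methoxy-6-propylbenzaldehyde
Conditions: Bu4NF, AcOH, THF, 0 °C to rt
Reagents that add atoms: none
Why: Fluoride-mediated desilylation, driven by the strong Si–F bond and the good para-formylphenoxide leaving group, should free the phenol, with acetic acid buffering the phenoxide so that the aldehyde is untouched.

**Step 4**
Reactants: 10 1-fluoro-3,5-dimethoxybenzene; 11 pentylmagnesium bromide
Product: 16 2,4-dimethoxy-6-pentylbenzoic acid, via aryllithium 12 (not isolated), via aryne 13 (not isolated), via arylmagnesium bromide 14 (not isolated), via magnesium carboxylate 15 (not isolated)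
Conditions: n-BuLi, THF, −78 °C; then n-C5H11MgBr (excess), −78 °C to rt; then CO2 (g), −20 °C to rt; 1 M aq. HCl work-up
Reagents that add atoms: carbon dioxide, O=C=O
Why: The same three-component aryne coupling on the symmetric fluoroarene should apply: ortho-lithiation between F and OMe, loss of LiF to aryne 13, pentyl addition distal to the flanking methoxy group, and carboxylation of 14 at the carbon ortho to OMe.

**Step 5**
Reactants: 16 2,4-dimethoxy-6-pentylbenzoic acid; 9 4-hydroxy-2-methoxy-6-propylbenzaldehyde
Product: 18 4-formyl-3-methoxy-5-propylphenyl 2,4-dimethoxy-6-pentylbenzoate, via mixed trifluoroacetic anhydride 17 (not isolated)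
Conditions: (CF3CO)2O, toluene, rt
Reagents that add atoms: none
Why: In this mixed-anhydride esterification (the usual depside coupling for di-ortho-substituted benzoic acids), 17 should ionise towards an acylium ion stabilised by the ortho and para methoxy groups, which the phenol oxygen of 9 captures while the aldehyde stays inert.

**Step 6**
Reactants: 18 4-formyl-3-methoxy-5-propylphenyl 2,4-dimethoxy-6-pentylbenzoate
Product: 19 4-[(2,4-dimethoxy-6-pentylbenzoyl)oxy]-2-methoxy-6-propylbenzoic acid
Conditions: NaClO2, NaH2PO4, 2-methyl-2-butene (large excess), t-BuOH/THF/H2O, 0 °C to rt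
Reagents that add atoms: sodium chlorite, [Na+].[O-]Cl=O
Why: Pinnick oxidation with chlorous acid should convert the hindered aldehyde to the acid at mildly acidic pH without cleaving the aryl ester, while 2-methyl-2-butene scavenges hypochlorous acid and so protects the electron-rich ring A from chlorination.

**Compound list**

1 | 3-fluoro-5-methoxyphenol | COc1cc(O)cc(F)c1 | starting material
2 | (3-fluoro-5-methoxyphenoxy)triisopropylsilane | COc1cc(F)cc(O[Si](C(C)C)(C(C)C)C(C)C)c1 | intermediate
3 | propylmagnesium chloride | CCC[Mg]Cl | starting material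
4 | [2-fluoro-6-methoxy-4-(triisopropylsilyloxy)phenyl]lithium | [Li]c1c(F)cc(O[Si](C(C)C)(C(C)C)C(C)C)cc1OC | intermediate
5 | 3-methoxy-5-(triisopropylsilyloxy)benzyne (1,2-didehydro-3-methoxy-5-(triisopropylsilyloxy)benzene) | COC1=CC(O[Si](C(C)C)(C(C)C)C(C)C)=CC#C1 | intermediate
6 | [2-methoxy-6-propyl-4-(triisopropylsilyloxy)phenyl]magnesium chloride | CCCc1cc(O[Si](C(C)C)(C(C)C)C(C)C)cc(OC)c1[Mg]Cl | intermediate
7 | chloromagnesium (dimethylamino)[2-methoxy-6-propyl-4-(triisopropylsilyloxy)phenyl]methanolate | CCCc1cc(O[Si](C(C)C)(C(C)C)C(C)C)cc(OC)c1C(O[Mg]Cl)N(C)C | intermediate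
8 | 2-methoxy-6-propyl-4-(triisopropylsilyloxy)benzaldehyde | CCCc1cc(O[Si](C(C)C)(C(C)C)C(C)C)cc(OC)c1C=O | intermediate
9 | 4-hydroxy-2-methoxy-6-propylbenzaldehyde | CCCc1cc(O)cc(OC)c1C=O | intermediate
10 | 1-fluoro-3,5-dimethoxybenzene | COc1cc(F)cc(OC)c1 | starting material
11 | pentylmagnesium bromide | CCCCC[Mg]Br | starting material
12 | (2-fluoro-4,6-dimethoxyphenyl)lithium | [Li]c1c(F)cc(OC)cc1OC | intermediate
13 | 3,5-dimethoxybenzyne (1,2-didehydro-3,5-dimethoxybenzene) | COC1=CC(OC)=CC#C1 | intermediate
14 | (2,4-dimethoxy-6-pentylphenyl)magnesium bromide | CCCCCc1cc(OC)cc(OC)c1[Mg]Br | intermediate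
15 | bromomagnesium 2,4-dimethoxy-6-pentylbenzoate | CCCCCc1cc(OC)cc(OC)c1C(=O)O[Mg]Br | intermediate
16 | 2,4-dimethoxy-6-pentylbenzoic acid | CCCCCc1cc(OC)cc(OC)c1C(=O)O | intermediate
17 | 2,4-dimethoxy-6-pentylbenzoic trifluoroacetic anhydride | CCCCCc1cc(OC)cc(OC)c1C(=O)OC(=O)C(F)(F)F | intermediate
18 | 4-formyl-3-methoxy-5-propylphenyl 2,4-dimethoxy-6-pentylbenzoate | CCCCCc1cc(OC)cc(OC)c1C(=O)Oc1cc(CCC)c(C=O)c(OC)c1 | intermediate
19 | 4-[(2,4-dimethoxy-6-pentylbenzoyl)oxy]-2-methoxy-6-propylbenzoic acid | CCCCCc1cc(OC)cc(OC)c1C(=O)Oc1cc(CCC)c(C(=O)O)c(OC)c1 | target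

**Step count and risks**

Total steps: 6. Longest linear sequence: 5 steps (1, 2, 3, 5, 6); step 4 is a one-step branch for ring A.

Steps most likely to fail, riskiest first:

1. Step 2. Control may be lost at the aryne stage: the aryne may be captured by the aryllithium or by butyl species instead of the Grignard reagent, the Grignard reagent may transfer a beta-hydride to the aryne, or deprotonation may occur beside the silyloxy group and give the wrong aryne. The fallback sets out from 2 and comes back at 8, using addition–elimination in place of elimination–addition. Compound 2 is lithiated as before, but aryllithium 4 is quenched with DMF at −78 °C before any LiF is lost. The adduct formed in the flask is lithium (dimethylamino)[2-fluoro-6-methoxy-4-(triisopropylsilyloxy)phenyl]methanolate F1 and dilute HCl work-up converts F1 into 2-fluoro-6-methoxy-4-(triisopropylsilyloxy)benzaldehyde F2 from which any regioisomer can be removed by chromatography. Condensation of F2 with cyclohexylamine (toluene, MgSO4, rt) should give (E)-N-cyclohexyl-1-[2-fluoro-6-methoxy-4-(triisopropylsilyloxy)phenyl]methanimine F3 in which the imine nitrogen can chelate an incoming Grignard reagent. Propylmagnesium chloride 3 in THF should then displace the ortho fluoride of F3 (the better leaving group of the two ortho substituents) by chelation-assisted nucleophilic aromatic substitution. This should give (E)-N-cyclohexyl-1-[2-methoxy-6-propyl-4-(triisopropylsilyloxy)phenyl]methanimine F4 and hydrolysis of F4 with aqueous acetic acid on work-up gives 8.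

2. Step 5. Acyl transfer from the hindered mixed anhydride to the weakly nucleophilic para-formylphenol may be slow, so that trifluoroacetylation of the phenol or self-acylation of the electron-rich ring A takes over. The fallback sets out from 16 (with 8 as partner, so step 3 is bypassed) and comes back at 18. Acid 16 is converted with cyanuric fluoride and pyridine in CH2Cl2 into 2,4-dimethoxy-6-pentylbenzoyl fluoride F5 which is a small and stable acylating agent suited to hindered couplings. Acyl fluoride F5 is then combined with silyl ether 8 and catalytic Bu4NF in THF/MeCN: fluoride unmasks the phenoxide from 8, the phenoxide attacks F5 to give 18, and the fluoride released carries the chain.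

3. Step 6. Hypochlorous acid may chlorinate ring A faster than it is scavenged, or the doubly ortho-substituted aldehyde may oxidise incompletely. The fallback sets out from 2 and comes back at 19, carrying the ring B carboxyl at the acid oxidation level throughout. Arylmagnesium chloride 6 is generated as in step 2 and quenched with CO2 to give chloromagnesium 2-methoxy-6-propyl-4-(triisopropylsilyloxy)benzoate F6 and HCl work-up converts F6 into 2-methoxy-6-propyl-4-(triisopropylsilyloxy)benzoic acid F7 as the isolated product. Benzylation of F7 (BnBr, KHCO3, DMF) gives benzyl 2-methoxy-6-propyl-4-(triisopropylsilyloxy)benzoate F8 and desilylation of F8 (Bu4NF, AcOH, THF) gives benzyl 4-hydroxy-2-methoxy-6-propylbenzoate F9 as the phenol partner. Coupling of F9 with 16 through mixed anhydride 17 (trifluoroacetic anhydride, toluene) gives 4-(benzyloxycarbonyl)-3-methoxy-5-propylphenyl 2,4-dimethoxy-6-pentylbenzoate F10 and hydrogenolysis of F10 (H2, Pd/C, EtOAc) should then release 19 without an oxidant.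

**Further compounds**

F1 | step 2 | lithium (dimethylamino)[2-fluoro-6-methoxy-4-(triisopropylsilyloxy)phenyl]methanolate | COc1cc(O[Si](C(C)C)(C(C)C)C(C)C)cc(F)c1C(O[Li])N(C)C
F2 | step 2 | 2-fluoro-6-methoxy-4-(triisopropylsilyloxy)benzaldehyde | COc1cc(O[Si](C(C)C)(C(C)C)C(C)C)cc(F)c1C=O
F3 | step 2 | (E)-N-cyclohexyl-1-[2-fluoro-6-methoxy-4-(triisopropylsilyloxy)phenyl]methanimine | COc1cc(O[Si](C(C)C)(C(C)C)C(C)C)cc(F)c1/C=N/C1CCCCC1
F4 | step 2 | (E)-N-cyclohexyl-1-[2-methoxy-6-propyl-4-(triisopropylsilyloxy)phenyl]methanimine | CCCc1cc(O[Si](C(C)C)(C(C)C)C(C)C)cc(OC)c1/C=N/C1CCCCC1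
F5 | step 5 | 2,4-dimethoxy-6-pentylbenzoyl fluoride | CCCCCc1cc(OC)cc(OC)c1C(F)=O
F6 | step 6 | chloromagnesium 2-methoxy-6-propyl-4-(triisopropylsilyloxy)benzoate | CCCc1cc(O[Si](C(C)C)(C(C)C)C(C)C)cc(OC)c1C(=O)O[Mg]Cl
F7 | step 6 | 2-methoxy-6-propyl-4-(triisopropylsilyloxy)benzoic acid | CCCc1cc(O[Si](C(C)C)(C(C)C)C(C)C)cc(OC)c1C(=O)O
F8 | step 6 | benzyl 2-methoxy-6-propyl-4-(triisopropylsilyloxy)benzoate | CCCc1cc(O[Si](C(C)C)(C(C)C)C(C)C)cc(OC)c1C(=O)OCc1ccccc1
F9 | step 6 | benzyl 4-hydroxy-2-methoxy-6-propylbenzoate | CCCc1cc(O)cc(OC)c1C(=O)OCc1ccccc1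
F10 | step 6 | 4-(benzyloxycarbonyl)-3-methoxy-5-propylphenyl 2,4-dimethoxy-6-pentylbenzoate | CCCCCc1cc(OC)cc(OC)c1C(=O)Oc1cc(CCC)c(C(=O)OCc2ccccc2)c(OC)c1
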